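**Retrosynthetic overview**
1. The last C–C bond is C3–C1′, made by Suzuki–Miyaura coupling of a 3-iodochromone (A/C rings, saturated side chain already in place) with a prenylated resorcinol boronate (B ring), followed by global MOM removal. The prenyl alkene therefore never meets I+ or H2/Pd.
2. The pyranone (C) ring is the only ring built. It comes from DMF-DMA/I2 cyclisation of a 2-hydroxyacetophenone whose single free ortho phenol lies para to the side chain.
3. The side chain comes from Sonogashira coupling with 2-methylbut-3-yn-2-ol and hydrogenation. The 6- (not 8-) position is fixed by iodinating ortho to the free phenol of dibenzyl phloroacetophenone, capping that phenol as MOM, and freeing the other ortho phenol by hydrogenolysis.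
4. The B-ring boronate comes from resorcinol: bis-MOM ether, ortho-lithiation/prenylation between the two OMOM groups, bromination, Br/Li exchange and borylation.
5. Ring order: A and B rings are bought as benzene derivatives; the C ring is closed in step 6; the two halves are joined in step 11.

Assumption: the target has no stereocentre and no E/Z-capable alkene, so it is achiral and "single enantiomer" needs no stereocontrol; compound 1 is taken as a catalogue compound (the dibenzyl ether of 2,4,6-trihydroxyacetophenone).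

**Route**

Step 1
Reactants: 1 1-[2,4-bis(benzyloxy)-6-hydroxyphenyl]ethan-1-one
Product: 2 1-[4,6-bis(benzyloxy)-2-hydroxy-3-iodophenyl]ethan-1-one
Conditions: BnMe3N+ ICl2− (1.1 eq), NaHCO3, CH2Cl2–MeOH (5:2), rt
Reagents that add atoms: benzyltrimethylammonium dichloroiodate, C[N+](C)(C)Cc1ccccc1.Cl[I-]Cl
Why: Electrophilic aromatic iodination (SEAr) goes ortho to the free, chelated phenol (the CH between OH and OBn), as is usual for 2-hydroxy-4,6-dialkoxyacetophenones, and the bicarbonate buffer keeps the benzyl ethers intact.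

Step 2
Reactants: 2 1-[4,6-bis(benzyloxy)-2-hydroxy-3-iodophenyl]ethan-1-one
Product: 3 1-[4,6-bis(benzyloxy)-3-iodo-2-(methoxymethoxy)phenyl]ethan-1-one
Conditions: NaH (1.2 eq), MOMCl (1.5 eq), DMF, 0 °C to rt
Reagents that add atoms: chloromethyl methyl ether (MOMCl), COCCl
Why: Williamson-type O-alkylation of the sodium phenoxide caps the oxygen next to iodine (the future 5-O), which stops benzofuran formation in the Sonogashira step and later stops this oxygen from closing the pyranone ring.

Step 3
Reactants: 3 1-[4,6-bis(benzyloxy)-3-iodo-2-(methoxymethoxy)phenyl]ethan-1-one; 4 2-methylbut-3-yn-2-ol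
Product: 5 1-[4,6-bis(benzyloxy)-3-(3-hydroxy-3-methylbut-1-yn-1-yl)-2-(methoxymethoxy)phenyl]ethan-1-one
Conditions: PdCl2(PPh3)2 (5 mol %), CuI (10 mol %), Et3N–DMF, 80 °C
Reagents that add atoms: none
Why: Sonogashira coupling of the aryl iodide with the terminal alkyne brings in all five side-chain carbons with the tertiary alcohol already in place; the alcohol needs no protection.

Step 4
Reactants: 5 1-[4,6-bis(benzyloxy)-3-(3-hydroxy-3-methylbut-1-yn-1-yl)-2-(methoxymethoxy)phenyl]ethan-1-one
Product: 6 1-[4,6-dihydroxy-3-(3-hydroxy-3-methylbutyl)-2-(methoxymethoxy)phenyl]ethan-1-one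
Conditions: H2 (1 atm), 10% Pd/C, EtOAc–MeOH, rt
Reagents that add atoms: none
Why: Catalytic hydrogenation saturates the alkyne and hydrogenolyses both benzyl ethers in one operation, which frees the ortho phenol that is not next to the side chain while the MOM ether and tertiary alcohol are inert.

Step 5
Reactants: 6 1-[4,6-dihydroxy-3-(3-hydroxy-3-methylbutyl)-2-(methoxymethoxy)phenyl]ethan-1-one
Product: 7 1-[6-hydroxy-3-(3-hydroxy-3-methylbutyl)-2,4-bis(methoxymethoxy)phenyl]ethan-1-one
Conditions: MOMCl (1.1 eq), i-Pr2NEt (1.5 eq), CH2Cl2, 0 °C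
Reagents that add atoms: chloromethyl methyl ether (MOMCl), COCCl
Why: Chemoselective MOM etherification takes the para phenol only, because the ortho phenol is locked in a hydrogen bond to the ketone and the tertiary alcohol is too hindered at 0 °C with one equivalent; this protection prevents O-methylation by DMF-DMA in the next step.

Step 6
Reactants: 7 1-[6-hydroxy-3-(3-hydroxy-3-methylbutyl)-2,4-bis(methoxymethoxy)phenyl]ethan-1-one
Product: 9 6-(3-hydroxy-3-methylbutyl)-3-iodo-5,7-bis(methoxymethoxy)-4H-chromen-4-one, via enaminone 8 (not isolated)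
Conditions: DMF-DMA, toluene, 90 °C; evaporate; then I2 (1.2 eq), pyridine, CHCl3, rt
Reagents that add atoms: N,N-dimethylformamide dimethyl acetal, COC(OC)N(C)C; iodine, II
Why: Condensation of the methyl ketone with DMF-DMA gives the enaminone, and iodine then causes α-iodination and ring closure by the only free ortho phenol with loss of dimethylamine (Gammill 3-iodochromone synthesis), so the side chain must end up at C6.

Step 7
Reactants: 10 resorcinol
Product: 11 1,3-bis(methoxymethoxy)benzene
Conditions: MOMCl (2.4 eq), i-Pr2NEt (3 eq), CH2Cl2, 0 °C to rt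
Reagents that add atoms: chloromethyl methyl ether (MOMCl), COCCl
Why: Double O-alkylation (MOM protection) installs the groups that direct the lithiation in the next step.

Step 8
Reactants: 11 1,3-bis(methoxymethoxy)benzene; 12 1-bromo-3-methylbut-2-ene (prenyl bromide)
Product: 14 1,3-bis(methoxymethoxy)-2-(3-methylbut-2-en-1-yl)benzene, via aryllithium 13 (not isolated)
Conditions: n-BuLi (1.1 eq), THF, 0 °C to rt; then CuI (10 mol %), 12, −78 °C to rt
Reagents that add atoms: none
Why: Directed ortho-metalation occurs at C2, the position flanked by both OMOM groups, and the aryllithium is allylated by prenyl bromide at the unhindered CH2 terminus (copper-assisted SN2).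

Step 9
Reactants: 14 1,3-bis(methoxymethoxy)-2-(3-methylbut-2-en-1-yl)benzene
Product: 15 1-bromo-2,4-bis(methoxymethoxy)-3-(3-methylbut-2-en-1-yl)benzene
Conditions: NBS (1.0 eq), DMF, 0 °C, dark
Reagents that add atoms: N-bromosuccinimide, O=C1CCC(=O)N1Br
Why: SEAr bromination goes to C4 (para to one OMOM, ortho to the other; both such positions are equivalent), and in dry DMF at 0 °C the electron-rich ring reacts faster than the trisubstituted alkene.

Step 10
Reactants: 15 1-bromo-2,4-bis(methoxymethoxy)-3-(3-methylbut-2-en-1-yl)benzene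
Product: 17 2-[2,4-bis(methoxymethoxy)-3-(3-methylbut-2-en-1-yl)phenyl]-4,4,5,5-tetramethyl-1,3,2-dioxaborolane, via aryllithium 16 (not isolated)
Conditions: n-BuLi (1.05 eq), THF, −78 °C; then i-PrOBpin, −78 °C to rt; H2O
Reagents that add atoms: 2-isopropoxy-4,4,5,5-tetramethyl-1,3,2-dioxaborolane, CC(C)OB1OC(C)(C)C(C)(C)O1
Why: Bromine–lithium exchange at −78 °C is faster than deprotonation of the benzylic/allylic CH2, and the aryllithium is trapped by the borate ester to give the pinacol boronate.

Step 11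
Reactants: 9 6-(3-hydroxy-3-methylbutyl)-3-iodo-5,7-bis(methoxymethoxy)-4H-chromen-4-one; 17 2-[2,4-bis(methoxymethoxy)-3-(3-methylbut-2-en-1-yl)phenyl]-4,4,5,5-tetramethyl-1,3,2-dioxaborolane
Product: 18 3-[2,4-bis(methoxymethoxy)-3-(3-methylbut-2-en-1-yl)phenyl]-6-(3-hydroxy-3-methylbutyl)-5,7-bis(methoxymethoxy)-4H-chromen-4-one
Conditions: Pd(dppf)Cl2 (5 mol %), K2CO3 (3 eq), 17 (1.3 eq), dioxane–H2O (5:1), 80 °C
Reagents that add atoms: none
Why: Suzuki–Miyaura cross-coupling of the reactive α-iodoenone C–I bond with the aryl boronate builds the isoflavone, and the MOM ethers, prenyl alkene and free tertiary alcohol tolerate the weakly basic conditions.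

Step 12
Reactants: 18 3-[2,4-bis(methoxymethoxy)-3-(3-methylbut-2-en-1-yl)phenyl]-6-(3-hydroxy-3-methylbutyl)-5,7-bis(methoxymethoxy)-4H-chromen-4-one
Product: 19 3-[2,4-dihydroxy-3-(3-methylbut-2-en-1-yl)phenyl]-5,7-dihydroxy-6-(3-hydroxy-3-methylbutyl)-4H-chromen-4-one (CNP0076924.0)
Conditions: 1 M HCl in MeOH, 40 °C, stop at full conversion; NaHCO3 quench
Reagents that add atoms: none
Why: Acid-catalysed acetal exchange removes all four phenolic MOM ethers under dilute, low-temperature conditions chosen so that neither the prenyl group nor the tertiary alcohol cyclises onto a neighbouring phenol; no stereocentre is present.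

**Compound list**
1 | 1-[2,4-bis(benzyloxy)-6-hydroxyphenyl]ethan-1-one | CC(=O)c1c(O)cc(OCc2ccccc2)cc1OCc1ccccc1 | starting material
2 | 1-[4,6-bis(benzyloxy)-2-hydroxy-3-iodophenyl]ethan-1-one | CC(=O)c1c(O)c(I)c(OCc2ccccc2)cc1OCc1ccccc1 | intermediate
3 | 1-[4,6-bis(benzyloxy)-3-iodo-2-(methoxymethoxy)phenyl]ethan-1-one | CC(=O)c1c(OCOC)c(I)c(OCc2ccccc2)cc1OCc1ccccc1 | intermediate
4 | 2-methylbut-3-yn-2-ol | CC(C)(O)C#C | starting material
5 | 1-[4,6-bis(benzyloxy)-3-(3-hydroxy-3-methylbut-1-yn-1-yl)-2-(methoxymethoxy)phenyl]ethan-1-one | CC(=O)c1c(OCOC)c(C#CC(C)(C)O)c(OCc2ccccc2)cc1OCc1ccccc1 | intermediate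
6 | 1-[4,6-dihydroxy-3-(3-hydroxy-3-methylbutyl)-2-(methoxymethoxy)phenyl]ethan-1-one | CC(=O)c1c(OCOC)c(CCC(C)(C)O)c(O)cc1O | intermediate
7 | 1-[6-hydroxy-3-(3-hydroxy-3-methylbutyl)-2,4-bis(methoxymethoxy)phenyl]ethan-1-one | CC(=O)c1c(OCOC)c(CCC(C)(C)O)c(OCOC)cc1O | intermediate
8 | (E)-3-(dimethylamino)-1-[6-hydroxy-3-(3-hydroxy-3-methylbutyl)-2,4-bis(methoxymethoxy)phenyl]prop-2-en-1-one | CN(C)/C=C/C(=O)c1c(OCOC)c(CCC(C)(C)O)c(OCOC)cc1O | intermediate
9 | 6-(3-hydroxy-3-methylbutyl)-3-iodo-5,7-bis(methoxymethoxy)-4H-chromen-4-one | COCOc1cc2occ(I)c(=O)c2c(OCOC)c1CCC(C)(C)O | intermediate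
10 | resorcinol (benzene-1,3-diol) | Oc1cccc(O)c1 | starting material
11 | 1,3-bis(methoxymethoxy)benzene | COCOc1cccc(OCOC)c1 | intermediate
12 | 1-bromo-3-methylbut-2-ene (prenyl bromide) | CC(C)=CCBr | starting material
13 | [2,6-bis(methoxymethoxy)phenyl]lithium | [Li]c1c(OCOC)cccc1OCOC | intermediate
14 | 1,3-bis(methoxymethoxy)-2-(3-methylbut-2-en-1-yl)benzene | COCOc1cccc(OCOC)c1CC=C(C)C | intermediate
15 | 1-bromo-2,4-bis(methoxymethoxy)-3-(3-methylbut-2-en-1-yl)benzene | COCOc1ccc(Br)c(OCOC)c1CC=C(C)C | intermediate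
16 | [2,4-bis(methoxymethoxy)-3-(3-methylbut-2-en-1-yl)phenyl]lithium | [Li]c1ccc(OCOC)c(CC=C(C)C)c1OCOC | intermediate
17 | 2-[2,4-bis(methoxymethoxy)-3-(3-methylbut-2-en-1-yl)phenyl]-4,4,5,5-tetramethyl-1,3,2-dioxaborolane | COCOc1ccc(B2OC(C)(C)C(C)(C)O2)c(OCOC)c1CC=C(C)C | intermediate
18 | 3-[2,4-bis(methoxymethoxy)-3-(3-methylbut-2-en-1-yl)phenyl]-6-(3-hydroxy-3-methylbutyl)-5,7-bis(methoxymethoxy)-4H-chromen-4-one | COCOc1ccc(-c2coc3cc(OCOC)c(CCC(C)(C)O)c(OCOC)c3c2=O)c(OCOC)c1CC=C(C)C | intermediate
19 | 3-[2,4-dihydroxy-3-(3-methylbut-2-en-1-yl)phenyl]-5,7-dihydroxy-6-(3-hydroxy-3-methylbutyl)-4H-chromen-4-one | CC(C)=CCc1c(O)ccc(-c2coc3cc(O)c(CCC(C)(C)O)c(O)c3c2=O)c1O | target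

**Totals**
Total step count: 12. Longest linear sequence: 8 steps (steps 1–6, 11, 12); the B-ring branch is 4 steps (steps 7–10).

**Three steps most likely to fail, with fallbacks**

Step 12 (most at risk): the acid that removes the MOM groups can also cyclise the prenyl group or the tertiary alcohol onto a neighbouring phenol to give dimethylchromans. The fallback sets out from 18 and avoids Brønsted acid altogether. TMSOTf and 2,2′-bipyridyl in CH2Cl2 at 0 °C to rt turn the aryl MOM ethers into aryl silyl ethers and silylate the tertiary alcohol. This gives 3-[3-(3-methylbut-2-en-1-yl)-2,4-bis(trimethylsilyloxy)phenyl]-6-[3-methyl-3-(trimethylsilyloxy)butyl]-5,7-bis(trimethylsilyloxy)-4H-chromen-4-one F5. K2CO3 in MeOH at 0 °C then cleaves all five silyl ethers, and the route is rejoined at 19.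

Step 9: NBS may attack the prenyl alkene or over-brominate. The fallback sets out from 11 and reverses the order so that NBS never meets an alkene. Compound 11 is brominated first (NBS, DMF, 0 °C) to 1-bromo-2,4-bis(methoxymethoxy)benzene F3. LDA in THF at −78 °C, which does not exchange the bromine, then deprotonates between the two OMOM groups to give [3-bromo-2,6-bis(methoxymethoxy)phenyl]lithium F4 (not isolated). Allylation with 12 (CuI cat., −78 °C to rt) returns the route at 15.

Step 3: the iodide is electron-rich and flanked by two alkoxy groups, so the Sonogashira coupling may be slow and alkyne homocoupling may compete. The fallback sets out from 3 and uses an sp3 boron partner instead of an alkyne. 2-Methylbut-3-en-2-ol is hydroborated with 9-BBN-H (THF, rt) to 9-(3-hydroxy-3-methylbutyl)-9-borabicyclo[3.3.1]nonane F1. B-alkyl Suzuki–Miyaura coupling of F1 with 3 (Pd(dppf)Cl2, K3PO4, DMF–H2O, 60 °C) gives 1-[4,6-bis(benzyloxy)-3-(3-hydroxy-3-methylbutyl)-2-(methoxymethoxy)phenyl]ethan-1-one F2. Hydrogenolysis of the two benzyl ethers (H2, Pd/C, EtOAc–MeOH) returns the route at 6.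

**Further compounds**
F1 | step 3 | 9-(3-hydroxy-3-methylbutyl)-9-borabicyclo[3.3.1]nonane | CC(C)(O)CCB1C2CCCC1CCC2
F2 | step 3 | 1-[4,6-bis(benzyloxy)-3-(3-hydroxy-3-methylbutyl)-2-(methoxymethoxy)phenyl]ethan-1-one | CC(=O)c1c(OCOC)c(CCC(C)(C)O)c(OCc2ccccc2)cc1OCc1ccccc1
F3 | step 9 | 1-bromo-2,4-bis(methoxymethoxy)benzene | COCOc1ccc(Br)c(OCOC)c1
F4 | step 9 | [3-bromo-2,6-bis(methoxymethoxy)phenyl]lithium | [Li]c1c(OCOC)ccc(Br)c1OCOC
F5 | step 12 | 3-[3-(3-methylbut-2-en-1-yl)-2,4-bis(trimethylsilyloxy)phenyl]-6-[3-methyl-3-(trimethylsilyloxy)butyl]-5,7-bis(trimethylsilyloxy)-4H-chromen-4-one | CC(C)=CCc1c(O[Si](C)(C)C)ccc(-c2coc3cc(O[Si](C)(C)C)c(CCC(C)(C)O[Si](C)(C)C)c(O[Si](C)(C)C)c3c2=O)c1O[Si](C)(C)C
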